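**Plan**
- Retrosynthesis removes the two aryl tosylates, then cuts the tetralin C1–C8a bond. The ring C/D aryltetralin (C1 aryl, C2 CH2OH, C3 OH and CH2OH) is a constitutional isomer of a 2-aryl-4-benzyl-3-(hydroxymethyl)oxolan-4-ol, in which C1 is bonded to the oxygen of the C3 hydroxymethyl group instead of to C8a, so a bis-oxolane is the precursor.
- The biaryl bond between C5 of ring B and C5 of ring C is cut next (Suzuki–Miyaura). This gives two bromo-oxolane monomers that differ in the benzyl ring and in phenol protection (tosyl on rings A and B, benzyl on rings C and D).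
- Each oxolane is cut at C5 (lactone carbonyl reduced to CH2), C4–OH (enolate oxidation), C4–CH2Ar (enolate alkylation) and C2–C3 (Evans syn-aldol of a succinate imide with a protected 5-bromovanillin).
- Forward, each monomer goes: aldol and lactonisation to a trans paraconic lactone, acid to CH2OH to silyl ether, C-benzylation, hydroxylation, lactone to oxolane. One half is then borylated and coupled to the other, silyl and benzyl groups are removed, acid converts only the ring C oxolane into the tetralin, and the tosylates are cleaved last.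
- Stereochemistry: (S)-4-benzyloxazolidin-2-one sets C2 and C3 of both oxolanes (syn-aldol gives 2,3-trans). C4 follows from attack anti to the C3 substituent. Tetralin C1 is set in the key step by the adjacent C2 centre.

Key step: step 25

Abbreviations in names: Ts = 4-methylphenylsulfonyl, TBS = tert-butyldimethylsilyl, Bn = benzyl. Ring A = 3-oxy-4-methoxybenzyl ring, ring B = biaryl ring carrying the oxolane, ring C = biaryl ring carrying the tetralin, ring D = aromatic ring of the tetralin.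

**Step 1**
Reactants: 1 (S)-4-benzyl-1,3-oxazolidin-2-one; 2 methyl 4-chloro-4-oxobutanoate
Product: 3 methyl 4-[(4S)-4-benzyl-2-oxo-1,3-oxazolidin-3-yl]-4-oxobutanoate
Conditions: n-BuLi, THF, −78 °C; then 2, −78 to 0 °C
Reagents that add atoms: none
Why: N-acylation of the lithiated oxazolidinone by the acid chloride is a standard imide formation in which the methyl ester is not attacked at low temperature.

**Step 2**
Reactants: 4 5-bromovanillin (3-bromo-4-hydroxy-5-methoxybenzaldehyde)
Product: 5 2-bromo-4-formyl-6-methoxyphenyl 4-methylbenzenesulfonate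
Conditions: TsCl, Et3N, DMAP (cat.), CH2Cl2, 0 °C to rt
Reagents that add atoms: p-toluenesulfonyl chloride, Cc1ccc(cc1)S(Cl)(=O)=O
Why: O-sulfonylation of the phenol gives the electron-poor aryl tosylate that later keeps the ring B oxolane from ionising, while the aldehyde is inert.

**Step 3**
Reactants: 3 methyl 4-[(4S)-4-benzyl-2-oxo-1,3-oxazolidin-3-yl]-4-oxobutanoate; 5 2-bromo-4-formyl-6-methoxyphenyl 4-methylbenzenesulfonate
Product: 7 (4S)-4-benzyl-3-{[(2S,3S)-2-(3-bromo-5-methoxy-4-tosyloxyphenyl)-5-oxooxolan-3-yl]carbonyl}-1,3-oxazolidin-2-one, via syn-aldol hydroxy ester 6 (not isolated)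
Conditions: Bu2BOTf, iPr2NEt, CH2Cl2, −78 to 0 °C; then 5, −78 to 0 °C; pH 7 buffer, MeOH, H2O2, 0 °C; crude stirred with TsOH·H2O (cat.), CH2Cl2, rt
Reagents that add atoms: none
Why: In this Evans syn-aldol reaction the Z-boron enolate of the imide adds to the aldehyde through a closed chair transition state on the face away from the auxiliary benzyl group, which sets the aryl carbinol centre (S) and the adjacent carbonyl-bearing centre (S) together, and the γ-hydroxy ester then closes to the 2,3-trans lactone.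

**Step 4**
Reactants: 7 trans lactone imide
Product: 8 (2S,3S)-2-(3-bromo-5-methoxy-4-tosyloxyphenyl)-5-oxooxolane-3-carboxylic acid
Conditions: LiOH, H2O2, THF/H2O, 0 °C; Na2SO3; then HCl to pH 2
Reagents that add atoms: hydrogen peroxide, OO
Why: Hydroperoxide cleavage of the exocyclic imide carbonyl is the standard auxiliary removal, and any lactone opened by hydroxide recloses on acidification because only the γ-lactone is accessible.

**Step 5**
Reactants: 8 paraconic acid
Product: 9 (4R,5S)-5-(3-bromo-5-methoxy-4-tosyloxyphenyl)-4-(hydroxymethyl)oxolan-2-one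
Conditions: BH3·SMe2, THF, 0 °C to rt; then MeOH
Reagents that add atoms: none
Why: Borane reduces a carboxylic acid through its acyloxyborane much faster than a lactone, and the non-basic medium should avoid translactonisation onto the new primary alcohol.

**Step 6**
Reactants: 9 hydroxymethyl lactone
Product: 10 (4R,5S)-5-(3-bromo-5-methoxy-4-tosyloxyphenyl)-4-(TBSO-methyl)oxolan-2-one
Conditions: TBSCl, imidazole, CH2Cl2, 0 °C to rt
Reagents that add atoms: tert-butyldimethylsilyl chloride, CC(C)(C)[Si](C)(C)Cl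
Why: Silylation of the primary alcohol blocks lactone migration and alkoxide formation during the two enolate steps that follow.

**Step 7**
Reactants: 11 3-hydroxy-4-methoxybenzyl alcohol (isovanillyl alcohol)
Product: 12 5-(hydroxymethyl)-2-methoxyphenyl 4-methylbenzenesulfonate
Conditions: TsCl, K2CO3, acetone, rt
Reagents that add atoms: p-toluenesulfonyl chloride, Cc1ccc(cc1)S(Cl)(=O)=O
Why: Carbonate ionises only the phenol, so sulfonylation is selective for the phenolic oxygen and the benzylic alcohol stays free.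

**Step 8**
Reactants: 12 5-(hydroxymethyl)-2-methoxyphenyl 4-methylbenzenesulfonate
Product: 13 5-(bromomethyl)-2-methoxyphenyl 4-methylbenzenesulfonate
Conditions: PBr3, CH2Cl2, 0 °C
Reagents that add atoms: phosphorus tribromide, BrP(Br)Br
Why: Benzylic alcohols are converted into bromides by PBr3 through a phosphite ester and bromide displacement, and the aryl tosylate is untouched.

**Step 9**
Reactants: 10 silyloxymethyl lactone; 13 5-(bromomethyl)-2-methoxyphenyl 4-methylbenzenesulfonate
Product: 14 (3S,4R,5S)-5-(3-bromo-5-methoxy-4-tosyloxyphenyl)-3-(4-methoxy-3-tosyloxybenzyl)-4-(TBSO-methyl)oxolan-2-one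
Conditions: LiN(SiMe3)2, THF, −78 °C; then 13, −78 to −30 °C
Reagents that add atoms: none
Why: Alkylation of the lithium lactone enolate with a reactive benzylic bromide is expected to occur trans to the C4 silyloxymethyl group, although this C3 configuration is erased again when the enolate is re-formed in step 10.

**Step 10**
Reactants: 14 benzylated lactone
Product: 15 (3S,4R,5S)-5-(3-bromo-5-methoxy-4-tosyloxyphenyl)-3-hydroxy-3-(4-methoxy-3-tosyloxybenzyl)-4-(TBSO-methyl)oxolan-2-one
Conditions: KN(SiMe3)2, THF, −78 °C; then 2-(phenylsulfonyl)-3-phenyloxaziridine, −78 °C; AcOH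
Reagents that add atoms: 2-(phenylsulfonyl)-3-phenyloxaziridine, O=S(=O)(N1OC1c1ccccc1)c1ccccc1
Why: Oxidation of the potassium enolate by the N-sulfonyloxaziridine should take place on the face anti to the adjacent silyloxymethyl group, placing the hydroxyl trans and the benzyl group cis to it, which is the configuration of the oxolane carbinol carbon.

**Step 11**
Reactants: 15 hydroxy lactone
Product: 17 (3S,4R,5S)-5-(3-bromo-5-methoxy-4-tosyloxyphenyl)-3-(4-methoxy-3-tosyloxybenzyl)-4-(TBSO-methyl)oxolan-3-ol, via lactol 16 (not isolated)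
Conditions: iBu2AlH, CH2Cl2, −78 °C; then Et3SiH, BF3·OEt2, −78 to −30 °C; aq. KNaC4H4O6
Reagents that add atoms: none
Why: Partial reduction of the lactone to the lactol followed by ionic hydrogenation of the derived oxocarbenium ion removes the carbonyl oxygen without touching the three stereocentres, and the tosylated aryl group at C5 does not support ionisation of the benzylic C–O bond.

**Step 12**
Reactants: 4 5-bromovanillin
Product: 18 4-benzyloxy-3-bromo-5-methoxybenzaldehyde
Conditions: BnBr, K2CO3, DMF, rt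
Reagents that add atoms: benzyl bromide, BrCc1ccccc1
Why: Williamson etherification of the phenoxide gives a benzyl ether that survives bases, hydrides and cross-coupling and is removed later by hydrogenolysis without affecting the tosylates.

**Step 13**
Reactants: 3 succinate imide; 18 4-benzyloxy-3-bromo-5-methoxybenzaldehyde
Product: 20 (4S)-4-benzyl-3-{[(2S,3S)-2-(4-benzyloxy-3-bromo-5-methoxyphenyl)-5-oxooxolan-3-yl]carbonyl}-1,3-oxazolidin-2-one, via syn-aldol hydroxy ester 19 (not isolated)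
Conditions: Bu2BOTf, iPr2NEt, CH2Cl2, −78 to 0 °C; then 18, −78 to 0 °C; pH 7 buffer, MeOH, H2O2, 0 °C; crude stirred with TsOH·H2O (cat.), CH2Cl2, rt
Reagents that add atoms: none
Why: The same Evans syn-aldol reaction and lactonisation as in step 3 set the (S) aryl carbinol centre and the (S) neighbouring centre under control of the auxiliary.

**Step 14**
Reactants: 20 trans lactone imide
Product: 21 (2S,3S)-2-(4-benzyloxy-3-bromo-5-methoxyphenyl)-5-oxooxolane-3-carboxylic acid
Conditions: LiOH, H2O2, THF/H2O, 0 °C; Na2SO3; then HCl to pH 2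
Reagents that add atoms: hydrogen peroxide, OO
Why: Hydroperoxide attacks the exocyclic imide carbonyl selectively, and acidification restores the γ-lactone.

**Step 15**
Reactants: 21 paraconic acid
Product: 22 (4R,5S)-5-(4-benzyloxy-3-bromo-5-methoxyphenyl)-4-(hydroxymethyl)oxolan-2-one
Conditions: BH3·SMe2, THF, 0 °C to rt; then MeOH
Reagents that add atoms: none
Why: Chemoselective borane reduction of the carboxylic acid leaves the lactone, the aryl bromide and the benzyl ether intact.

**Step 16**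
Reactants: 22 hydroxymethyl lactone
Product: 23 (4R,5S)-5-(4-benzyloxy-3-bromo-5-methoxyphenyl)-4-(TBSO-methyl)oxolan-2-one
Conditions: TBSCl, imidazole, CH2Cl2, 0 °C to rt
Reagents that add atoms: tert-butyldimethylsilyl chloride, CC(C)(C)[Si](C)(C)Cl
Why: Silyl protection of the primary alcohol prevents lactone migration in the enolate chemistry.

**Step 17**
Reactants: 24 4-benzyloxy-3-methoxybenzyl alcohol
Product: 25 1-benzyloxy-4-(bromomethyl)-2-methoxybenzene
Conditions: PBr3, CH2Cl2, 0 °C; used at once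
Reagents that add atoms: phosphorus tribromide, BrP(Br)Br
Why: PBr3 converts the electron-rich benzylic alcohol into the bromide under conditions that leave the aryl benzyl ether alone.

**Step 18**
Reactants: 23 silyloxymethyl lactone; 25 1-benzyloxy-4-(bromomethyl)-2-methoxybenzene
Product: 26 (3S,4R,5S)-5-(4-benzyloxy-3-bromo-5-methoxyphenyl)-3-(4-benzyloxy-3-methoxybenzyl)-4-(TBSO-methyl)oxolan-2-one
Conditions: LiN(SiMe3)2, THF, −78 °C; then 25, −78 to −30 °C
Reagents that add atoms: none
Why: Lactone enolate alkylation with the benzylic bromide installs the ring D benzyl group trans to the C4 substituent, and the C3 configuration is reset in the next step.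

**Step 19**
Reactants: 26 benzylated lactone
Product: 27 (3S,4R,5S)-5-(4-benzyloxy-3-bromo-5-methoxyphenyl)-3-(4-benzyloxy-3-methoxybenzyl)-3-hydroxy-4-(TBSO-methyl)oxolan-2-one
Conditions: KN(SiMe3)2, THF, −78 °C; then 2-(phenylsulfonyl)-3-phenyloxaziridine, −78 °C; AcOH
Reagents that add atoms: 2-(phenylsulfonyl)-3-phenyloxaziridine, O=S(=O)(N1OC1c1ccccc1)c1ccccc1
Why: Enolate oxidation by the oxaziridine anti to the silyloxymethyl group should give the tertiary alcohol with hydroxyl trans and benzyl cis to that group.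

**Step 20**
Reactants: 27 hydroxy lactone
Product: 29 (3S,4R,5S)-5-(4-benzyloxy-3-bromo-5-methoxyphenyl)-3-(4-benzyloxy-3-methoxybenzyl)-4-(TBSO-methyl)oxolan-3-ol, via lactol 28 (not isolated)
Conditions: iBu2AlH, CH2Cl2, −78 °C; then Et3SiH, BF3·OEt2, −78 to −40 °C; aq. KNaC4H4O6
Reagents that add atoms: none
Why: Lactol formation and silane reduction of the oxocarbenium ion convert the lactone into the cyclic ether, and the benzylic C–O bond should hold at low temperature because the ring C benzyl ether, flanked by bromine and methoxy, is twisted out of conjugation and is a poor donor.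

**Step 21**
Reactants: 29 bromo-oxolane of the ring C/D half
Product: 30 (3S,4R,5S)-5-[4-benzyloxy-3-methoxy-5-(4,4,5,5-tetramethyl-1,3,2-dioxaborolan-2-yl)phenyl]-3-(4-benzyloxy-3-methoxybenzyl)-4-(TBSO-methyl)oxolan-3-ol
Conditions: B2pin2, PdCl2(dppf) (cat.), KOAc, 1,4-dioxane, 90 °C
Reagents that add atoms: bis(pinacolato)diboron, CC1(C)OB(OC1(C)C)B1OC(C)(C)C(C)(C)O1
Why: Miyaura borylation proceeds by oxidative addition of the aryl bromide to zerovalent palladium and acetate-assisted transmetalation with the diboron, and it tolerates the free tertiary alcohol, the silyl ether and the benzyl ethers.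

**Step 22**
Reactants: 17 bromo-oxolane of the ring A/B half; 30 pinacol boronate of the ring C/D half
Product: 31 bis-oxolane biaryl in which C5 of ring B (former C–Br of 17) is bonded to C5 of ring C (former C–B of 30); rings A and B are tosylates, rings C and D are benzyl ethers and both hydroxymethyl groups are TBS ethers
Conditions: PdCl2(dppf) (cat.), K3PO4, 1,4-dioxane/H2O, 90 °C
Reagents that add atoms: none
Why: Suzuki–Miyaura coupling forms the biaryl bond because the aryl bromide undergoes oxidative addition far faster than the aryl tosylates with this bisphosphine catalyst, and each partner carries only one ortho substituent.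

**Step 23**
Reactants: 31 bis-silyl biaryl
Product: 32 bis-oxolane biaryl with both hydroxymethyl groups free; rings A and B tosylates, rings C and D benzyl ethers
Conditions: Bu4NF, AcOH, THF, 0 °C to rt
Reagents that add atoms: none
Why: Fluoride cleaves both primary silyl ethers, and buffering with acetic acid keeps the aryl tosylates from being attacked.

**Step 24**
Reactants: 32 dibenzyl ether
Product: 33 bis-oxolane biaryl with free phenols on rings C and D, tosylates on rings A and B and all four alcohols free (both oxolanes 2S,3R,4S in 2-aryl numbering)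
Conditions: H2 (1 atm), 10% Pd/C, EtOAc/MeOH, rt
Reagents that add atoms: none
Why: Hydrogenolysis removes the two aryl benzyl ethers much faster than it attacks aryl tosylates or the benzylic C–O bonds of the oxolanes, and frees the para phenol that ring C needs for the next step.

**Step 25**
Reactants: 33 bis-oxolane ditosylate
Product: 34 ditosylate of the target: the ring C oxolane is converted into the (1S,2S,3S)-1-aryl-7-hydroxy-2,3-bis(hydroxymethyl)-6-methoxytetralin-3-ol and the ring B oxolane is unchanged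
Conditions: CF3CO2H, CH2Cl2/MeCN (dilute), 0 °C to rt
Reagents that add atoms: none
Why: Protonation of the ring oxygen of the oxolane on ring C and C2–O heterolysis give a benzylic cation that is stabilised as a protonated para-quinone methide by the free para phenol of ring C, whereas the oxolane on ring B stays closed because its para oxygen is a sulfonate and cannot donate. The cation is trapped by the 4-hydroxy-3-methoxybenzyl ring through the carbon para to its methoxy group, an intramolecular Friedel–Crafts alkylation of the kind known for the acid isomerisation of 2-aryl-4-benzyltetrahydrofuran lignans into aryltetralins. The six-membered carbocycle closes in a 6-endo-trig mode with respect to the attacked arene bond, forming C1–C8a, and the former ring oxygen remains as the C3 hydroxymethyl group. The new C1 centre is controlled by the adjacent C2 centre, since the arene adds to the cation face that places the ring C aryl group pseudo-equatorial and trans to the C2 hydroxymethyl group, and reversible reclosure of the oxolane returns unreacted cation to starting material. Site selectivity between the two oxolanes rests on the free versus tosylated para phenol, regioselectivity on the arene rests on the carbon para to methoxy being both more activated and less hindered than the one ortho to it, and ring A cannot act as a nucleophile because of its own tosylate. C2 and C3 of the tetralin are carried over unchanged from C3 and C4 of the oxolane.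

**Step 26**
Reactants: 34 ditosylate of the target
Product: 35 CNP0252244.1 (target)
Conditions: KOH, MeOH/H2O, 65 °C, N2; then HCl to pH 5
Reagents that add atoms: none
Why: Hydroxide attacks sulfur of the two aryl sulfonates (S–O cleavage) and releases the ring A and ring B phenols without touching any stereocentre.

**Compound list**
1 | (S)-4-benzyl-1,3-oxazolidin-2-one | O=C1OC[C@H](Cc2ccccc2)N1 | starting material
2 | methyl 4-chloro-4-oxobutanoate | COC(=O)CCC(Cl)=O | starting material
3 | methyl 4-[(4S)-4-benzyl-2-oxo-1,3-oxazolidin-3-yl]-4-oxobutanoate | COC(=O)CCC(=O)N1[C@@H](Cc2ccccc2)COC1=O | intermediate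
4 | 5-bromovanillin (3-bromo-4-hydroxy-5-methoxybenzaldehyde) | COc1cc(C=O)cc(Br)c1O | starting material
5 | 2-bromo-4-formyl-6-methoxyphenyl 4-methylbenzenesulfonate | COc1cc(C=O)cc(Br)c1OS(=O)(=O)c1ccc(C)cc1 | intermediate
6 | methyl (3S,4S)-3-{[(4S)-4-benzyl-2-oxo-1,3-oxazolidin-3-yl]carbonyl}-4-(3-bromo-5-methoxy-4-tosyloxyphenyl)-4-hydroxybutanoate (syn-aldol hydroxy ester, not isolated) | COC(=O)C[C@H](C(=O)N1[C@@H](Cc2ccccc2)COC1=O)[C@H](O)c1cc(OC)c(OS(=O)(=O)c2ccc(C)cc2)c(Br)c1 | intermediate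
7 | (4S)-4-benzyl-3-{[(2S,3S)-2-(3-bromo-5-methoxy-4-tosyloxyphenyl)-5-oxooxolan-3-yl]carbonyl}-1,3-oxazolidin-2-one | O=C1C[C@H](C(=O)N2[C@@H](Cc3ccccc3)COC2=O)[C@@H](c2cc(OC)c(OS(=O)(=O)c3ccc(C)cc3)c(Br)c2)O1 | intermediate
8 | (2S,3S)-2-(3-bromo-5-methoxy-4-tosyloxyphenyl)-5-oxooxolane-3-carboxylic acid | O=C1C[C@H](C(=O)O)[C@@H](c2cc(OC)c(OS(=O)(=O)c3ccc(C)cc3)c(Br)c2)O1 | intermediate
9 | (4R,5S)-5-(3-bromo-5-methoxy-4-tosyloxyphenyl)-4-(hydroxymethyl)oxolan-2-one | O=C1C[C@H](CO)[C@@H](c2cc(OC)c(OS(=O)(=O)c3ccc(C)cc3)c(Br)c2)O1 | intermediate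
10 | (4R,5S)-5-(3-bromo-5-methoxy-4-tosyloxyphenyl)-4-(TBSO-methyl)oxolan-2-one | O=C1C[C@H](CO[Si](C)(C)C(C)(C)C)[C@@H](c2cc(OC)c(OS(=O)(=O)c3ccc(C)cc3)c(Br)c2)O1 | intermediate
11 | 3-hydroxy-4-methoxybenzyl alcohol (isovanillyl alcohol) | COc1ccc(CO)cc1O | starting material
12 | 5-(hydroxymethyl)-2-methoxyphenyl 4-methylbenzenesulfonate | COc1ccc(CO)cc1OS(=O)(=O)c1ccc(C)cc1 | intermediate
13 | 5-(bromomethyl)-2-methoxyphenyl 4-methylbenzenesulfonate | COc1ccc(CBr)cc1OS(=O)(=O)c1ccc(C)cc1 | intermediate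
14 | (3S,4R,5S)-5-(3-bromo-5-methoxy-4-tosyloxyphenyl)-3-(4-methoxy-3-tosyloxybenzyl)-4-(TBSO-methyl)oxolan-2-one | O=C1[C@@H](Cc2ccc(OC)c(OS(=O)(=O)c3ccc(C)cc3)c2)[C@H](CO[Si](C)(C)C(C)(C)C)[C@@H](c2cc(OC)c(OS(=O)(=O)c3ccc(C)cc3)c(Br)c2)O1 | intermediate
15 | (3S,4R,5S)-5-(3-bromo-5-methoxy-4-tosyloxyphenyl)-3-hydroxy-3-(4-methoxy-3-tosyloxybenzyl)-4-(TBSO-methyl)oxolan-2-one | O=C1[C@](O)(Cc2ccc(OC)c(OS(=O)(=O)c3ccc(C)cc3)c2)[C@H](CO[Si](C)(C)C(C)(C)C)[C@@H](c2cc(OC)c(OS(=O)(=O)c3ccc(C)cc3)c(Br)c2)O1 | intermediate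
16 | lactol of 15: (3S,4R,5S)-5-(3-bromo-5-methoxy-4-tosyloxyphenyl)-3-(4-methoxy-3-tosyloxybenzyl)-4-(TBSO-methyl)oxolane-2,3-diol, both C2 epimers (not isolated) | OC1[C@](O)(Cc2ccc(OC)c(OS(=O)(=O)c3ccc(C)cc3)c2)[C@H](CO[Si](C)(C)C(C)(C)C)[C@@H](c2cc(OC)c(OS(=O)(=O)c3ccc(C)cc3)c(Br)c2)O1 | intermediate
17 | (3S,4R,5S)-5-(3-bromo-5-methoxy-4-tosyloxyphenyl)-3-(4-methoxy-3-tosyloxybenzyl)-4-(TBSO-methyl)oxolan-3-ol | C1[C@](O)(Cc2ccc(OC)c(OS(=O)(=O)c3ccc(C)cc3)c2)[C@H](CO[Si](C)(C)C(C)(C)C)[C@@H](c2cc(OC)c(OS(=O)(=O)c3ccc(C)cc3)c(Br)c2)O1 | intermediate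
18 | 4-benzyloxy-3-bromo-5-methoxybenzaldehyde | COc1cc(C=O)cc(Br)c1OCc1ccccc1 | intermediate
19 | methyl (3S,4S)-3-{[(4S)-4-benzyl-2-oxo-1,3-oxazolidin-3-yl]carbonyl}-4-(4-benzyloxy-3-bromo-5-methoxyphenyl)-4-hydroxybutanoate (syn-aldol hydroxy ester, not isolated) | COC(=O)C[C@H](C(=O)N1[C@@H](Cc2ccccc2)COC1=O)[C@H](O)c1cc(OC)c(OCc2ccccc2)c(Br)c1 | intermediate
20 | (4S)-4-benzyl-3-{[(2S,3S)-2-(4-benzyloxy-3-bromo-5-methoxyphenyl)-5-oxooxolan-3-yl]carbonyl}-1,3-oxazolidin-2-one | O=C1C[C@H](C(=O)N2[C@@H](Cc3ccccc3)COC2=O)[C@@H](c2cc(OC)c(OCc3ccccc3)c(Br)c2)O1 | intermediate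
21 | (2S,3S)-2-(4-benzyloxy-3-bromo-5-methoxyphenyl)-5-oxooxolane-3-carboxylic acid | O=C1C[C@H](C(=O)O)[C@@H](c2cc(OC)c(OCc3ccccc3)c(Br)c2)O1 | intermediate
22 | (4R,5S)-5-(4-benzyloxy-3-bromo-5-methoxyphenyl)-4-(hydroxymethyl)oxolan-2-one | O=C1C[C@H](CO)[C@@H](c2cc(OC)c(OCc3ccccc3)c(Br)c2)O1 | intermediate
23 | (4R,5S)-5-(4-benzyloxy-3-bromo-5-methoxyphenyl)-4-(TBSO-methyl)oxolan-2-one | O=C1C[C@H](CO[Si](C)(C)C(C)(C)C)[C@@H](c2cc(OC)c(OCc3ccccc3)c(Br)c2)O1 | intermediate
24 | 4-benzyloxy-3-methoxybenzyl alcohol | COc1cc(CO)ccc1OCc1ccccc1 | starting material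
25 | 1-benzyloxy-4-(bromomethyl)-2-methoxybenzene | COc1cc(CBr)ccc1OCc1ccccc1 | intermediate
26 | (3S,4R,5S)-5-(4-benzyloxy-3-bromo-5-methoxyphenyl)-3-(4-benzyloxy-3-methoxybenzyl)-4-(TBSO-methyl)oxolan-2-one | O=C1[C@@H](Cc2ccc(OCc3ccccc3)c(OC)c2)[C@H](CO[Si](C)(C)C(C)(C)C)[C@@H](c2cc(OC)c(OCc3ccccc3)c(Br)c2)O1 | intermediate
27 | (3S,4R,5S)-5-(4-benzyloxy-3-bromo-5-methoxyphenyl)-3-(4-benzyloxy-3-methoxybenzyl)-3-hydroxy-4-(TBSO-methyl)oxolan-2-one | O=C1[C@](O)(Cc2ccc(OCc3ccccc3)c(OC)c2)[C@H](CO[Si](C)(C)C(C)(C)C)[C@@H](c2cc(OC)c(OCc3ccccc3)c(Br)c2)O1 | intermediate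
28 | lactol of 27: (3S,4R,5S)-5-(4-benzyloxy-3-bromo-5-methoxyphenyl)-3-(4-benzyloxy-3-methoxybenzyl)-4-(TBSO-methyl)oxolane-2,3-diol, both C2 epimers (not isolated) | OC1[C@](O)(Cc2ccc(OCc3ccccc3)c(OC)c2)[C@H](CO[Si](C)(C)C(C)(C)C)[C@@H](c2cc(OC)c(OCc3ccccc3)c(Br)c2)O1 | intermediate
29 | (3S,4R,5S)-5-(4-benzyloxy-3-bromo-5-methoxyphenyl)-3-(4-benzyloxy-3-methoxybenzyl)-4-(TBSO-methyl)oxolan-3-ol | C1[C@](O)(Cc2ccc(OCc3ccccc3)c(OC)c2)[C@H](CO[Si](C)(C)C(C)(C)C)[C@@H](c2cc(OC)c(OCc3ccccc3)c(Br)c2)O1 | intermediate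
30 | (3S,4R,5S)-5-[4-benzyloxy-3-methoxy-5-(4,4,5,5-tetramethyl-1,3,2-dioxaborolan-2-yl)phenyl]-3-(4-benzyloxy-3-methoxybenzyl)-4-(TBSO-methyl)oxolan-3-ol | C1[C@](O)(Cc2ccc(OCc3ccccc3)c(OC)c2)[C@H](CO[Si](C)(C)C(C)(C)C)[C@@H](c2cc(OC)c(OCc3ccccc3)c(B3OC(C)(C)C(C)(C)O3)c2)O1 | intermediate
31 | bis-oxolane biaryl: 17 and 29 joined at their former C–Br carbons (C5 of ring B to C5 of ring C); rings A and B tosylates, rings C and D benzyl ethers, both CH2OTBS; each oxolane 2S,3R,4S in 2-aryl numbering | COc1ccc(C[C@@]2(O)CO[C@H](c3cc(OC)c(OS(=O)(=O)c4ccc(C)cc4)c(-c4cc([C@H]5OC[C@](O)(Cc6ccc(OCc7ccccc7)c(OC)c6)[C@@H]5CO[Si](C)(C)C(C)(C)C)cc(OC)c4OCc4ccccc4)c3)[C@H]2CO[Si](C)(C)C(C)(C)C)cc1OS(=O)(=O)c1ccc(C)cc1 | intermediate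
32 | bis-oxolane biaryl as 31 with both CH2OH free | COc1ccc(C[C@@]2(O)CO[C@H](c3cc(OC)c(OS(=O)(=O)c4ccc(C)cc4)c(-c4cc([C@H]5OC[C@](O)(Cc6ccc(OCc7ccccc7)c(OC)c6)[C@@H]5CO)cc(OC)c4OCc4ccccc4)c3)[C@H]2CO)cc1OS(=O)(=O)c1ccc(C)cc1 | intermediate
33 | bis-oxolane ditosylate with free phenols on rings C and D (substrate of the key step) | COc1ccc(C[C@@]2(O)CO[C@H](c3cc(OC)c(OS(=O)(=O)c4ccc(C)cc4)c(-c4cc([C@H]5OC[C@](O)(Cc6ccc(O)c(OC)c6)[C@@H]5CO)cc(OC)c4O)c3)[C@H]2CO)cc1OS(=O)(=O)c1ccc(C)cc1 | intermediate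
34 | ditosylate of the target (ring C carries the 1S,2S,3S aryltetralin, ring B the 2S,3R,4S oxolane) | COc1ccc(C[C@@]2(O)CO[C@H](c3cc(OC)c(OS(=O)(=O)c4ccc(C)cc4)c(-c4cc([C@H]5c6cc(O)c(OC)cc6C[C@@](O)(CO)[C@@H]5CO)cc(OC)c4O)c3)[C@H]2CO)cc1OS(=O)(=O)c1ccc(C)cc1 | intermediate
35 | CNP0252244.1 | COc1ccc(C[C@@]2(O)CO[C@H](c3cc(OC)c(O)c(-c4cc([C@H]5c6cc(O)c(OC)cc6C[C@@](O)(CO)[C@@H]5CO)cc(OC)c4O)c3)[C@H]2CO)cc1O | target

**Step count and risks**

Total step count: 26. Longest linear sequence: 14 steps (steps 12, 13, 14, 15, 16, 18, 19, 20, 21, 22, 23, 24, 25, 26).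

Steps most likely to fail:

1. Step 25. The ionisation may not stay confined to the ring C oxolane, the cation may be intercepted intermolecularly by another electron-rich ring, or closure may occur ortho instead of para to the methoxy group. The fallback moves the transposition to the monomer stage, where only one oxolane exists, and sets out from 29. Treatment with BF3·OEt2 in CH2Cl2 (0 °C to rt) should ionise the oxolane, close the tetralin and remove the silyl ether to give the monomeric aryltetralin bromide F1. Miyaura borylation (B2pin2, PdCl2(dppf), KOAc, 1,4-dioxane) would give the aryltetralin pinacol boronate F2. Suzuki–Miyaura coupling of F2 with bromide 17 (PdCl2(dppf), K3PO4, aqueous 1,4-dioxane) would give the silylated tetralin–oxolane biaryl F3. Bu4NF with AcOH would give the desilylated dibenzyl ether F4, and hydrogenolysis (H2, Pd/C) of its two benzyl ethers comes back to the route at 34.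

2. Step 20. The oxocarbenium ion next to the free tertiary carbinol may undergo a 1,2-shift instead of hydride capture, or the Lewis acid may ionise the benzylic C–O bond and cause epimerisation or premature ring closure onto ring D. The fallback avoids both the enolate oxidation and the Lewis-acid deoxygenation and sets out from 26. Reduction with iBu2AlH (CH2Cl2, −78 °C) would give the lactol F5, and dehydration with MsCl and Et3N would give the 4-benzyl-2,3-dihydrofuran F6. Dimethyldioxirane should epoxidise the enol ether on the face anti to the silyloxymethyl group to give the acetal epoxide F7. LiBHEt3 (THF, 0 °C) would then open the epoxide at the acetal carbon and deliver the tertiary alcohol, coming back to the route at 29.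

3. Step 22. Transmetalation of the ortho-alkoxy boronate may be slow, so that protodeboronation or base-induced loss of a tosylate competes. The fallback replaces the boron-based coupling by a base-free Stille coupling and sets out from 29. Stannylation with Me3SnSnMe3 and Pd(PPh3)4 in toluene at 100 °C would give the aryl trimethylstannane F8. Coupling of F8 with bromide 17 (Pd(PPh3)4, CuI, CsF, DMF, 45 °C) comes back to the route at 31.

**Further compounds**
F1 | step 25 | (1S,2S,3S)-7-benzyloxy-1-(4-benzyloxy-3-bromo-5-methoxyphenyl)-2,3-bis(hydroxymethyl)-6-methoxy-1,2,3,4-tetrahydronaphthalen-3-ol (aryltetralin numbering, C1 bears the aryl group) | COc1cc(cc(Br)c1OCc1ccccc1)[C@H]1c2cc(OCc3ccccc3)c(OC)cc2C[C@@](O)(CO)[C@@H]1CO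
F2 | step 25 | pinacol boronate of F1 (boron in place of bromine) | COc1cc(cc(B2OC(C)(C)C(C)(C)O2)c1OCc1ccccc1)[C@H]1c2cc(OCc3ccccc3)c(OC)cc2C[C@@](O)(CO)[C@@H]1CO
F3 | step 25 | tetralin–oxolane biaryl: rings A and B tosylates, rings C and D benzyl ethers, oxolane CH2OTBS | COc1ccc(C[C@@]2(O)CO[C@H](c3cc(OC)c(OS(=O)(=O)c4ccc(C)cc4)c(-c4cc([C@H]5c6cc(OCc7ccccc7)c(OC)cc6C[C@@](O)(CO)[C@@H]5CO)cc(OC)c4OCc4ccccc4)c3)[C@H]2CO[Si](C)(C)C(C)(C)C)cc1OS(=O)(=O)c1ccc(C)cc1
F4 | step 25 | tetralin–oxolane biaryl as F3 with the oxolane CH2OH free | COc1ccc(C[C@@]2(O)CO[C@H](c3cc(OC)c(OS(=O)(=O)c4ccc(C)cc4)c(-c4cc([C@H]5c6cc(OCc7ccccc7)c(OC)cc6C[C@@](O)(CO)[C@@H]5CO)cc(OC)c4OCc4ccccc4)c3)[C@H]2CO)cc1OS(=O)(=O)c1ccc(C)cc1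
F5 | step 20 | lactol of 26: (3S,4R,5S)-5-(4-benzyloxy-3-bromo-5-methoxyphenyl)-3-(4-benzyloxy-3-methoxybenzyl)-4-(TBSO-methyl)oxolan-2-ol, both C2 epimers | OC1[C@@H](Cc2ccc(OCc3ccccc3)c(OC)c2)[C@H](CO[Si](C)(C)C(C)(C)C)[C@@H](c2cc(OC)c(OCc3ccccc3)c(Br)c2)O1
F6 | step 20 | (2S,3R)-2-(4-benzyloxy-3-bromo-5-methoxyphenyl)-4-(4-benzyloxy-3-methoxybenzyl)-3-(TBSO-methyl)-2,3-dihydrofuran | C1=C(Cc2ccc(OCc3ccccc3)c(OC)c2)[C@H](CO[Si](C)(C)C(C)(C)C)[C@@H](c2cc(OC)c(OCc3ccccc3)c(Br)c2)O1
F7 | step 20 | 4,5-epoxide of F6 with the epoxide oxygen trans to the silyloxymethyl group (2,6-dioxabicyclo[3.1.0]hexane) | [C@@H]12O[C@@]2(Cc3ccc(OCc4ccccc4)c(OC)c3)[C@H](CO[Si](C)(C)C(C)(C)C)[C@@H](c3cc(OC)c(OCc4ccccc4)c(Br)c3)O1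
F8 | step 22 | (3S,4R,5S)-5-[4-benzyloxy-3-methoxy-5-(trimethylstannyl)phenyl]-3-(4-benzyloxy-3-methoxybenzyl)-4-(TBSO-methyl)oxolan-3-ol | C1[C@](O)(Cc2ccc(OCc3ccccc3)c(OC)c2)[C@H](CO[Si](C)(C)C(C)(C)C)[C@@H](c2cc(OC)c(OCc3ccccc3)c([Sn](C)(C)C)c2)O1
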